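**Retrosynthetic overview**
1. The ester C–O bond is cut to give the ring-cis allylic alcohol and O-acetylvanillic acid. The arene ring is bought, not built.
2. The isopropyl group comes from an isopropenyl group by site-selective hydrogenation.
3. Key disconnection: ring bond C1–C10, between the carbinol carbon and its branched neighbour. It leads back to an open-chain (2Z,6Z)-10-chloro-enal. The allylic chloride is reduced to an allyl anion equivalent (allylchromium), which attacks the enal carbon. Two electrophilic carbons are joined, the ring closes, and both stereocentres are set under ligand control.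
4. The chloro-enal comes from (2Z,6Z)-farnesal, then (2Z,6Z)-farnesol, then neryl bromide plus dilithiated prenol. One Z alkene comes from nerol and the other from directed metalation.
5. Ring order: only one ring is formed, the ten-membered carbocycle, in step 5.

Numbering: C1 is the carbinol carbon and C10 is the carbon bearing isopropyl. The farnesane chain numbers give these two carbons the same numbers.

Assumption: the SMILES is read literally (both ring alkenes Z, C1 R, C10 S, acyloxy and isopropyl cis on the ring), and the (R,R)-salen ligand is taken to give this enantiomer; if the first run shows the opposite sense, the equally cheap (S,S)-ligand is used with nothing else changed.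

**Step 1**
Reactants: 1 nerol, (2Z)-3,7-dimethylocta-2,6-dien-1-ol
Product: 2 neryl bromide, (2Z)-1-bromo-3,7-dimethylocta-2,6-diene
Conditions: PBr3 (0.4 equiv), Et2O, −10 °C, 1 h, used crude
Reagents that add atoms: phosphorus tribromide, BrP(Br)Br
Why: Bromide displaces the phosphite ester formed in situ by SN2 at the primary allylic carbon (alcohol to bromide with PBr3), and at −10 °C neither allylic transposition nor Z to E isomerisation occurs; no stereocentre is made.

**Step 2**
Reactants: 2 neryl bromide; 3 prenol, 3-methylbut-2-en-1-ol (1.5 equiv)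
Product: 5 (2Z,6Z)-farnesol, via dilithiated prenol 4 (not isolated)
Conditions: 3, n-BuLi (2.2 equiv per 3), TMEDA (2.2 equiv per 3), Et2O–hexane, 0 °C to 23 °C, 20 h; then 2, THF, −78 °C to 0 °C; H2O
Reagents that add atoms: none
Why: Alkoxide-directed allylic lithiation removes a proton only from the methyl group cis to CH2OLi, and the chelated allyllithium 4 is alkylated at its CH2 terminus by the primary allylic bromide (SN2 allyl–allyl coupling), so the new trisubstituted alkene is Z and the Z alkene of 2 is carried over unchanged.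

**Step 3**
Reactants: 5 (2Z,6Z)-farnesol
Product: 6 (2Z,6Z)-farnesal, (2Z,6Z)-3,7,11-trimethyldodeca-2,6,10-trienal
Conditions: TEMPO (0.1 equiv), PhI(OAc)2 (1.1 equiv), MeCN–pH 7 buffer, 0 °C
Reagents that add atoms: none
Why: Oxoammonium oxidation (TEMPO/PhI(OAc)2) stops at the aldehyde and runs near neutral pH, so the Z enal does not isomerise to the E enal and the isolated alkenes are untouched.

**Step 4**
Reactants: 6 (2Z,6Z)-farnesal
Product: 7 (2Z,6Z)-10-chloro-3,7,11-trimethyldodeca-2,6,11-trienal (racemic at C10)
Conditions: N-chlorosuccinimide (1.0 equiv), PhSeCl (0.05 equiv), CH2Cl2, 0 °C to 23 °C, stopped at about 80 % conversion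
Reagents that add atoms: N-chlorosuccinimide, O=C1CCC(=O)N1Cl
Why: Selenium-catalysed ene-type allylic chlorination attacks the most electron-rich and least hindered alkene, the terminal Me2C=CH unit (the enal alkene is deactivated, the inner alkene is more hindered), and delivers the transposed secondary allylic chloride, whose racemic C10 centre is erased in step 5.

**Step 5 (key step)**
Reactants: 7 (2Z,6Z)-10-chloro-3,7,11-trimethyldodeca-2,6,11-trienal
Product: 10 (1S,2Z,6Z,10S)-3,7-dimethyl-10-(prop-1-en-2-yl)cyclodeca-2,6-dien-1-ol, via allylchromium salen complex 8 (not isolated), via trimethylsilyl ether 9 (not isolated)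
Conditions: CrCl3 (0.15 equiv), Mn powder (3 equiv), (R,R)-N,N'-bis(3,5-di-tert-butylsalicylidene)cyclohexane-1,2-diamine (0.30 equiv), Et3N (0.30 equiv), Me3SiCl (1.5 equiv), MeCN, 23 °C, 7 added over 20 h (final 2 mM); then K2CO3 (0.2 equiv), MeOH, 0 °C
Reagents that add atoms: none
Why: Proposed new method: divalent chromium salen, recycled by Mn, reduces the allylic C–Cl bond in two one-electron transfers, so the normally electrophilic allyl unit becomes a nucleophilic allylchromium (trivalent chromium on C12) that attacks the equally electrophilic enal carbon C1 through its γ-carbon C10 under pseudo-high dilution; because the salen-bound chromium has no free site, addition runs through an open transition state on an enal activated by a second chromium salen centre, which places C2 and C9 anti and gives the syn (ring-cis) C1/C10 pair while the chiral ligand selects the aldehyde face, and Me3SiCl releases the catalyst by forming 9; the closest known reaction types are the catalytic enantioselective, syn-selective Nozaki–Hiyama–Kishi crotylation with chromium salen complexes (ligand to chromium 2:1) and the CrCl2- or Pd/Et2Zn-mediated allyl halide–enal closures of ten-membered germacrane rings.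

**Step 6**
Reactants: 10 (1S,2Z,6Z,10S)-3,7-dimethyl-10-(prop-1-en-2-yl)cyclodeca-2,6-dien-1-ol
Product: 11 (1R,2Z,6Z,10S)-3,7-dimethyl-10-(propan-2-yl)cyclodeca-2,6-dien-1-ol
Conditions: RhCl(PPh3)3 (0.05 equiv), H2 (1 atm), benzene–EtOH 1:1, 23 °C, stopped after 1 equiv H2
Reagents that add atoms: none
Why: Homogeneous hydrogenation with RhCl(PPh3)3 is governed by steric access, so the exocyclic 1,1-disubstituted alkene is saturated well before the two trisubstituted ring alkenes; no stereocentre is touched, and the C1 descriptor changes from S to R only because the priority order of C2 and C10 is reversed.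

**Step 7**
Reactants: 11 (1R,2Z,6Z,10S)-3,7-dimethyl-10-(propan-2-yl)cyclodeca-2,6-dien-1-ol; 12 4-acetoxy-3-methoxybenzoic acid (1.3 equiv)
Product: 14 (1R,2Z,6Z,10S)-3,7-dimethyl-10-(propan-2-yl)cyclodeca-2,6-dien-1-yl 4-hydroxy-3-methoxybenzoate (target), via O-acetyl ester 13 (not isolated)
Conditions: DCC (1.4 equiv), DMAP (0.3 equiv), CH2Cl2, 0 °C to 23 °C; then pyrrolidine (3 equiv), 0 °C to 23 °C, 1 h
Reagents that add atoms: none
Why: Steglich esterification acylates the oxygen of 11 without breaking the C1–O bond, so both stereocentres are retained, and the aryl acetate of 13 is then removed by fast aminolysis with pyrrolidine, which leaves the hindered secondary alkyl benzoate alone.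

**Compound list**
1 | nerol, (2Z)-3,7-dimethylocta-2,6-dien-1-ol | CC(C)=CCC/C(C)=C\CO | starting material
2 | neryl bromide, (2Z)-1-bromo-3,7-dimethylocta-2,6-diene | CC(C)=CCC/C(C)=C\CBr | intermediate
3 | prenol, 3-methylbut-2-en-1-ol | CC(C)=CCO | starting material
4 | dilithiated prenol, lithium (2Z)-4-lithio-3-methylbut-2-en-1-olate (CH2Li cis to CH2OLi) | [Li]C/C(C)=C\CO[Li] | intermediate
5 | (2Z,6Z)-farnesol, (2Z,6Z)-3,7,11-trimethyldodeca-2,6,10-trien-1-ol | CC(C)=CCC/C(C)=C\CC/C(C)=C\CO | intermediate
6 | (2Z,6Z)-farnesal, (2Z,6Z)-3,7,11-trimethyldodeca-2,6,10-trienal | CC(C)=CCC/C(C)=C\CC/C(C)=C\C=O | intermediate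
7 | (2Z,6Z)-10-chloro-3,7,11-trimethyldodeca-2,6,11-trienal, racemic at C10 | C=C(C)C(Cl)CC/C(C)=C\CC/C(C)=C\C=O | intermediate
8 | allylchromium salen complex: trivalent chromium bound to the (R,R)-salen dianion and to C12 of the (2Z,6Z,10E)-3,7,11-trimethyl-1-oxododeca-2,6,10-trien-12-yl group | [Cr+3].[CH2-]/C(C)=C/CC/C(C)=C\CC/C(C)=C\C=O.CC(C)(C)c1cc(/C=N/[C@@H]2CCCC[C@H]2/N=C/c2cc(C(C)(C)C)cc(C(C)(C)C)c2[O-])c([O-])c(C(C)(C)C)c1 | intermediate
9 | trimethylsilyl ether of 10, {[(1S,2Z,6Z,10S)-3,7-dimethyl-10-(prop-1-en-2-yl)cyclodeca-2,6-dien-1-yl]oxy}trimethylsilane | C[Si](C)(C)O[C@H]1/C=C(/C)CC/C=C(/C)CC[C@H]1C(C)=C | intermediate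
10 | (1S,2Z,6Z,10S)-3,7-dimethyl-10-(prop-1-en-2-yl)cyclodeca-2,6-dien-1-ol (OH and isopropenyl cis) | O[C@H]1/C=C(/C)CC/C=C(/C)CC[C@H]1C(C)=C | intermediate
11 | (1R,2Z,6Z,10S)-3,7-dimethyl-10-(propan-2-yl)cyclodeca-2,6-dien-1-ol (OH and isopropyl cis) | O[C@H]1/C=C(/C)CC/C=C(/C)CC[C@H]1C(C)C | intermediate
12 | 4-acetoxy-3-methoxybenzoic acid (O-acetylvanillic acid) | CC(=O)Oc1ccc(C(=O)O)cc1OC | starting material
13 | (1R,2Z,6Z,10S)-3,7-dimethyl-10-(propan-2-yl)cyclodeca-2,6-dien-1-yl 4-acetoxy-3-methoxybenzoate | CC(=O)Oc1ccc(C(=O)O[C@H]2/C=C(/C)CC/C=C(/C)CC[C@H]2C(C)C)cc1OC | intermediate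
14 | (1R,2Z,6Z,10S)-3,7-dimethyl-10-(propan-2-yl)cyclodeca-2,6-dien-1-yl 4-hydroxy-3-methoxybenzoate | COc1cc(C(=O)O[C@H]2/C=C(/C)CC/C=C(/C)CC[C@H]2C(C)C)ccc1O | target

**Total step count:** 7. **Longest linear sequence:** 7 (1 to 14).

**Steps most likely to fail**

Step 2 (allyl–allyl alkylation). The risks are attack through the inner allyl terminus, SN2′ attack on 2, and elimination of 2.
- The fallback sets out from 2 and comes back at 5. It builds the Z alkene by stereoretentive cross-coupling instead of directed metalation.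
- The dianion of methyl acetoacetate (NaH, then n-BuLi, THF, 0 °C) is alkylated by 2 at its terminal carbon. This gives methyl (6Z)-7,11-dimethyl-3-oxododeca-6,10-dienoate F1.
- TsCl, N-methylimidazole and Et3N (CH2Cl2, 0 °C) give the enol tosylate methyl (2E,6Z)-7,11-dimethyl-3-(tosyloxy)dodeca-2,6,10-trienoate F2.
- MeZnCl with PdCl2(dppf) (THF, 23 °C) replaces the tosylate by methyl with retention. This gives methyl (2Z,6Z)-farnesoate F3.
- iBu2AlH (CH2Cl2, −78 °C) reduces F3 to 5.

Step 4 (site selectivity between the terminal and the inner trisubstituted alkene).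
- The fallback sets out from 6 and comes back at 8. It uses allylic oxidation of a methyl group in place of ene chlorination, and a primary rather than a secondary chloride.
- SeO2 (0.1 equiv) with t-BuOOH (CH2Cl2, 0 °C) has a well-established preference for the (E)-methyl group of the chain-end alkene. It gives (2Z,6Z,10E)-12-hydroxy-3,7,11-trimethyldodeca-2,6,10-trienal F4.
- N-chlorosuccinimide and Me2S (CH2Cl2, −20 °C) convert F4 into (2Z,6Z,10E)-12-chloro-3,7,11-trimethyldodeca-2,6,10-trienal F5.
- Under the conditions of step 5, F5 is reduced to the same allylchromium 8.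

Step 5 (the riskiest step). The risks are oligomerisation, pinacol coupling of the enal, and insufficient syn selectivity or enantioselectivity.
- The fallback sets out from 7 and comes back at 11. It separates ring closure from stereocontrol.
- PdCl2(PPh3)2 (0.1 equiv), Et2Zn, K2CO3 and DMA, with slow addition of 7, turn the π-allylpalladium into an allylzinc that adds to the enal. This gives (2Z,6Z)-3,7-dimethyl-10-(prop-1-en-2-yl)cyclodeca-2,6-dien-1-ol as a stereoisomer mixture F6.
- RhCl(PPh3)3 and H2 give (2Z,6Z)-3,7-dimethyl-10-(propan-2-yl)cyclodeca-2,6-dien-1-ol as a stereoisomer mixture F7.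
- Dess–Martin periodinane gives racemic (2Z,6Z)-3,7-dimethyl-10-(propan-2-yl)cyclodeca-2,6-dien-1-one F8.
- Both stereocentres are then set together by carbonyl-selective asymmetric hydrogenation with dynamic kinetic resolution: RuCl2[(R)-binap][(S,S)-dpen], KOtBu, i-PrOH, H2 (8 atm). C10 epimerises through the enolate, and only one enantiomer is reduced, from the face away from the isopropyl group. This gives the cis alcohol 11.

**Further compounds**
F1 | step 2 | methyl (6Z)-7,11-dimethyl-3-oxododeca-6,10-dienoate | CC(C)=CCC/C(C)=C\CCC(=O)CC(=O)OC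
F2 | step 2 | methyl (2E,6Z)-7,11-dimethyl-3-(tosyloxy)dodeca-2,6,10-trienoate | CC(C)=CCC/C(C)=C\CC/C(OS(=O)(=O)c1ccc(C)cc1)=C\C(=O)OC
F3 | step 2 | methyl (2Z,6Z)-farnesoate, methyl (2Z,6Z)-3,7,11-trimethyldodeca-2,6,10-trienoate | CC(C)=CCC/C(C)=C\CC/C(C)=C\C(=O)OC
F4 | step 4 | (2Z,6Z,10E)-12-hydroxy-3,7,11-trimethyldodeca-2,6,10-trienal | OC/C(C)=C/CC/C(C)=C\CC/C(C)=C\C=O
F5 | step 4 | (2Z,6Z,10E)-12-chloro-3,7,11-trimethyldodeca-2,6,10-trienal | ClC/C(C)=C/CC/C(C)=C\CC/C(C)=C\C=O
F6 | step 5 | (2Z,6Z)-3,7-dimethyl-10-(prop-1-en-2-yl)cyclodeca-2,6-dien-1-ol, stereoisomer mixture at C1 and C10 | OC1/C=C(/C)CC/C=C(/C)CCC1C(C)=C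
F7 | step 5 | (2Z,6Z)-3,7-dimethyl-10-(propan-2-yl)cyclodeca-2,6-dien-1-ol, stereoisomer mixture at C1 and C10 | OC1/C=C(/C)CC/C=C(/C)CCC1C(C)C
F8 | step 5 | (2Z,6Z)-3,7-dimethyl-10-(propan-2-yl)cyclodeca-2,6-dien-1-one, racemic | O=C1/C=C(/C)CC/C=C(/C)CCC1C(C)C
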